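## Retrosynthetic overview

- The target is a cis-fused furo[3,2-b]furan-2-one: lactone ring O1–C2–C3–C3a–C6a, oxolane ring O4–C5–C6–C6a–C3a. The strategy rests on quaternary C5 (CH3, aryl-dodecyl chain, O4, C6), which is the methine carbon of a secondary alkyl ether in which C6 has replaced hydrogen.
- Late stage: the phenol comes from its benzyl ether, the lactone bond O1–C2 from a tert-butyl ester and a cis tertiary hydroxyl at C6a, and the C6a methyl from methyl addition to a C6a ketone anti to the C3a arm.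
- Oxolane ring first: C5–C6 is made by rhodium-carbenoid insertion of alpha-alkoxy diazoketone 20 into the tertiary C5–H bond with retention, giving oxolan-3-one 21. The lactone ring is closed second.
- Diazoketone 20 comes from (2S)-alcohol 7 by O-alkylation with bromoacetic acid, auxiliary-controlled alkylation with tert-butyl bromoacetate (sets C3a), auxiliary cleavage and acylation of diazomethane.
- Alcohol 7 comes from (S)-propylene oxide and the Grignard reagent of bromide 4, itself made from 4-(benzyloxy)benzyl chloride and 1,10-dibromodecane.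

Key step: step 8

Remark: ethereal CH2N2 and MeTi(OiPr)3 are taken as pre-formed reagent solutions, and the locants of the furo[3,2-b]furan-2-one core (target: 3aS,5S,6aS) are used for the corresponding atoms of all intermediates.

## Route

Step 1
Reactants: 1 4-(benzyloxy)benzyl chloride; 2 1,10-dibromodecane
Product: 4 1-(benzyloxy)-4-(11-bromoundecyl)benzene, via benzylic Grignard reagent 3 (not isolated)
Conditions: Mg, THF, 0 °C (slow addition of 1); then 2 (3 equiv), Li2CuCl4 (3 mol%), THF, −10 °C → rt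
Reagents that add atoms: none
Why: Grignard formation followed by copper-catalysed sp3–sp3 cross-coupling with a primary bromide (Kochi coupling) joins the benzylic carbon to one end of the C10 chain, the excess of 2 suppressing double substitution; no stereocentre is involved.

Step 2
Reactants: 4 1-(benzyloxy)-4-(11-bromoundecyl)benzene; 5 (S)-propylene oxide
Product: 7 (2S)-14-[4-(benzyloxy)phenyl]tetradecan-2-ol, via alkyl Grignard reagent 6 (not isolated)
Conditions: Mg, THF, 50 °C; then CuI (10 mol%), 5, −30 → 0 °C; 1 M HCl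
Reagents that add atoms: none
Why: Copper-catalysed Grignard opening of a terminal epoxide is an SN2 attack at the unsubstituted CH2, so the stereocentre of 5 is not touched and becomes the (2S) carbinol.

Step 3
Reactants: 7 (2S)-14-[4-(benzyloxy)phenyl]tetradecan-2-ol; 8 bromoacetic acid
Product: 10 2-{[(2S)-14-(4-benzyloxyphenyl)tetradecan-2-yl]oxy}acetic acid, via sodium alkoxide 9 (not isolated)
Conditions: NaH (3.5 equiv), THF, 0 °C → rt; then 8, 50 °C; 1 M HCl
Reagents that add atoms: none
Why: Williamson ether synthesis in which the sodium alkoxide displaces bromide from the primary carbon of sodium bromoacetate, so the carbinol centre keeps its configuration.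

Step 4
Reactants: 10 2-{[(2S)-14-(4-benzyloxyphenyl)tetradecan-2-yl]oxy}acetic acid; 11 (4R)-4-benzyl-1,3-oxazolidin-2-one
Product: 13 (4R)-4-benzyl-3-(2-{[(2S)-14-(4-benzyloxyphenyl)tetradecan-2-yl]oxy}acetyl)-1,3-oxazolidin-2-one, via mixed pivalic anhydride 12 (not isolated)
Conditions: PivCl, Et3N, THF, −20 °C; then LiCl, 11, −20 °C → rt
Reagents that add atoms: none
Why: N-acylation of the oxazolidinone through a mixed anhydride (LiCl/Et3N activation) occurs at the unhindered alkoxyacetyl carbonyl and not at the pivaloyl carbonyl; no stereocentre is formed.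

Step 5
Reactants: 13 (4R)-4-benzyl-3-(2-{[(2S)-14-(4-benzyloxyphenyl)tetradecan-2-yl]oxy}acetyl)-1,3-oxazolidin-2-one; 14 tert-butyl bromoacetate
Product: 16 tert-butyl (3S)-4-[(4R)-4-benzyl-2-oxo-1,3-oxazolidin-3-yl]-3-{[(2S)-14-(4-benzyloxyphenyl)tetradecan-2-yl]oxy}-4-oxobutanoate, via sodium enolate 15 (not isolated)
Conditions: NaN(SiMe3)2, THF, −78 °C; then 14, −78 → −45 °C
Reagents that add atoms: none
Why: Evans asymmetric alkylation, in which the chelated sodium (Z)-enolate is shielded on one face by the benzyl group of the (4R) auxiliary, so the reactive alpha-bromo ester enters from the other face and sets the (S) centre that becomes C3a.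

Step 6
Reactants: 16 tert-butyl (3S)-4-[(4R)-4-benzyl-2-oxo-1,3-oxazolidin-3-yl]-3-{[(2S)-14-(4-benzyloxyphenyl)tetradecan-2-yl]oxy}-4-oxobutanoate
Product: 18 (2S)-4-tert-butoxy-2-{[(2S)-14-(4-benzyloxyphenyl)tetradecan-2-yl]oxy}-4-oxobutanoic acid, via peroxy acid 17 (not isolated)
Conditions: LiOH, H2O2, THF/H2O, 0 °C; then aq Na2SO3; 1 M HCl to pH 3
Reagents that add atoms: hydrogen peroxide (as LiOOH), `OO`
Why: Hydroperoxide cleavage of an N-acyl oxazolidinone attacks the exocyclic carbonyl selectively, and the hindered tert-butyl ester and the alpha-alkoxy centre should be left intact by this weakly basic nucleophile at 0 °C.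

Step 7
Reactants: 18 (2S)-4-tert-butoxy-2-{[(2S)-14-(4-benzyloxyphenyl)tetradecan-2-yl]oxy}-4-oxobutanoic acid
Product: 20 tert-butyl (3S)-5-diazo-4-oxo-3-{[(2S)-14-(4-benzyloxyphenyl)tetradecan-2-yl]oxy}pentanoate, via mixed carbonic anhydride 19 (not isolated)
Conditions: iBuOCOCl, N-methylmorpholine, THF, −20 °C; then CH2N2, Et2O, −20 °C → rt
Reagents that add atoms: diazomethane, `C=[N+]=[N-]`
Why: Acylation of diazomethane by a mixed carbonic anhydride (first stage of the Arndt–Eistert protocol) gives the alpha-diazoketone without an acid chloride, which spares the tert-butyl ester and the alpha-alkoxy stereocentre.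

Step 8
Reactants: 20 tert-butyl (3S)-5-diazo-4-oxo-3-{[(2S)-14-(4-benzyloxyphenyl)tetradecan-2-yl]oxy}pentanoate
Product: 21 tert-butyl 2-[(2S,5S)-5-{12-[4-(benzyloxy)phenyl]dodecyl}-5-methyl-3-oxooxolan-2-yl]acetate
Conditions: Rh2(OAc)4 (2 mol%), CH2Cl2, rt, slow addition of 20 at high dilution
Reagents that add atoms: none
Why: Rh2(OAc)4 takes up the diazo carbon with loss of N2 to give an electrophilic carbenoid on the divalent rhodium dimer, and its carbon (C6) attacks the hydridic tertiary C5–H bond next to the ether oxygen O4 through a three-centre transition state, forming C5–C6. The closest known reaction type is the rhodium-carbenoid 1,5 C–H insertion of alpha-alkoxy diazoketones to oxolan-3-ones. The oxolane ring closes through a five-membered cyclic transition state whose members (C6, the ketone carbon C6a, C3a, O4, C5) become the ring atoms. The new stereocentre C5 is controlled by the substrate, because insertion replaces hydrogen by carbon with retention, so the (2S) centre from (S)-propylene oxide becomes (5S) while the C3a centre is not involved. The step needs site selectivity, which is secured because the methine is the only C–H in a 1,5 relationship to the carbenoid and is both tertiary and oxygen-activated, whereas the methyl and chain C–H bonds would need six-membered transition states. It also needs chemoselectivity against capture of the carbenoid by the ester carbonyl or by a second diazo molecule, which rests on the poor donor ability of the hindered tert-butyl ester and on slow addition at high dilution.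

Step 9
Reactants: 21 tert-butyl 2-[(2S,5S)-5-{12-[4-(benzyloxy)phenyl]dodecyl}-5-methyl-3-oxooxolan-2-yl]acetate
Product: 22 tert-butyl 2-[(2S,3S,5S)-5-{12-[4-(benzyloxy)phenyl]dodecyl}-3-hydroxy-3,5-dimethyloxolan-2-yl]acetate
Conditions: MeTi(OiPr)3 (3 equiv), Et2O, −20 °C → rt; aq NH4Cl
Reagents that add atoms: methyltitanium triisopropoxide, `C[Ti](OC(C)C)(OC(C)C)OC(C)C`
Why: Non-basic organotitanium carbonyl addition is selective for the ketone over the ester and avoids enolisation or beta-elimination of the ring oxygen, and methyl should enter the C6a carbonyl from the face anti to the adjacent C3a acetate arm, giving the carbinol with hydroxyl cis to the arm.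

Step 10
Reactants: 22 tert-butyl 2-[(2S,3S,5S)-5-{12-[4-(benzyloxy)phenyl]dodecyl}-3-hydroxy-3,5-dimethyloxolan-2-yl]acetate
Product: 24 (3aS,5S,6aS)-5-{12-[4-(benzyloxy)phenyl]dodecyl}-5,6a-dimethylhexahydrofuro[3,2-b]furan-2-one, via hydroxy acid 23 (not isolated)
Conditions: TFA/CH2Cl2 (1:4), 0 °C → rt
Reagents that add atoms: none
Why: Acidolysis of the tert-butyl ester frees the acid, which closes the gamma-lactone onto the cis tertiary hydroxyl (acid-catalysed lactonisation, 5-exo-trig), and since only the cis-fused bicycle can form, any epimeric carbinol from step 9 stays open and is removed.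

Step 11
Reactants: 24 (3aS,5S,6aS)-5-{12-[4-(benzyloxy)phenyl]dodecyl}-5,6a-dimethylhexahydrofuro[3,2-b]furan-2-one
Product: 25 plakortone N, (3aS,5S,6aS)-5-[12-(4-hydroxyphenyl)dodecyl]-5,6a-dimethylhexahydrofuro[3,2-b]furan-2-one
Conditions: H2 (1 atm), 10% Pd/C, EtOAc, rt
Reagents that add atoms: none
Why: Catalytic hydrogenolysis of the benzyl aryl ether over Pd/C frees the phenol, and the lactone, the oxolane and the three stereocentres are inert to these conditions.

## Compound list

1 | 4-(benzyloxy)benzyl chloride | `ClCc1ccc(OCc2ccccc2)cc1` | starting material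
2 | 1,10-dibromodecane | `BrCCCCCCCCCCBr` | starting material
3 | [4-(benzyloxy)benzyl]magnesium chloride | `Cl[Mg]Cc1ccc(OCc2ccccc2)cc1` | intermediate
4 | 1-(benzyloxy)-4-(11-bromoundecyl)benzene | `BrCCCCCCCCCCCc1ccc(OCc2ccccc2)cc1` | intermediate
5 | (S)-propylene oxide | `C[C@H]1CO1` | starting material
6 | {11-[4-(benzyloxy)phenyl]undecyl}magnesium bromide | `Br[Mg]CCCCCCCCCCCc1ccc(OCc2ccccc2)cc1` | intermediate
7 | (2S)-14-[4-(benzyloxy)phenyl]tetradecan-2-ol | `C[C@H](O)CCCCCCCCCCCCc1ccc(OCc2ccccc2)cc1` | intermediate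
8 | bromoacetic acid | `OC(=O)CBr` | starting material
9 | sodium (2S)-14-[4-(benzyloxy)phenyl]tetradecan-2-olate | `C[C@H]([O-])CCCCCCCCCCCCc1ccc(OCc2ccccc2)cc1.[Na+]` | intermediate
10 | 2-{[(2S)-14-(4-benzyloxyphenyl)tetradecan-2-yl]oxy}acetic acid | `C[C@H](OCC(=O)O)CCCCCCCCCCCCc1ccc(OCc2ccccc2)cc1` | intermediate
11 | (4R)-4-benzyl-1,3-oxazolidin-2-one | `O=C1N[C@H](Cc2ccccc2)CO1` | starting material
12 | 2-{[(2S)-14-(4-benzyloxyphenyl)tetradecan-2-yl]oxy}acetic pivalic anhydride | `C[C@H](OCC(=O)OC(=O)C(C)(C)C)CCCCCCCCCCCCc1ccc(OCc2ccccc2)cc1` | intermediate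
13 | (4R)-4-benzyl-3-(2-{[(2S)-14-(4-benzyloxyphenyl)tetradecan-2-yl]oxy}acetyl)-1,3-oxazolidin-2-one | `C[C@H](OCC(=O)N1[C@H](Cc2ccccc2)COC1=O)CCCCCCCCCCCCc1ccc(OCc2ccccc2)cc1` | intermediate
14 | tert-butyl bromoacetate | `BrCC(=O)OC(C)(C)C` | starting material
15 | sodium (Z)-1-[(4R)-4-benzyl-2-oxo-1,3-oxazolidin-3-yl]-2-{[(2S)-14-(4-benzyloxyphenyl)tetradecan-2-yl]oxy}ethen-1-olate | `C[C@H](O/C=C(/N1[C@H](Cc2ccccc2)COC1=O)[O-])CCCCCCCCCCCCc1ccc(OCc2ccccc2)cc1.[Na+]` | intermediate
16 | tert-butyl (3S)-4-[(4R)-4-benzyl-2-oxo-1,3-oxazolidin-3-yl]-3-{[(2S)-14-(4-benzyloxyphenyl)tetradecan-2-yl]oxy}-4-oxobutanoate | `O=C1OC[C@@H](Cc2ccccc2)N1C(=O)[C@H](CC(=O)OC(C)(C)C)O[C@@H](C)CCCCCCCCCCCCc1ccc(OCc2ccccc2)cc1` | intermediate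
17 | (2S)-4-tert-butoxy-2-{[(2S)-14-(4-benzyloxyphenyl)tetradecan-2-yl]oxy}-4-oxobutaneperoxoic acid (lithium salt in the flask) | `OOC(=O)[C@H](CC(=O)OC(C)(C)C)O[C@@H](C)CCCCCCCCCCCCc1ccc(OCc2ccccc2)cc1` | intermediate
18 | (2S)-4-tert-butoxy-2-{[(2S)-14-(4-benzyloxyphenyl)tetradecan-2-yl]oxy}-4-oxobutanoic acid | `OC(=O)[C@H](CC(=O)OC(C)(C)C)O[C@@H](C)CCCCCCCCCCCCc1ccc(OCc2ccccc2)cc1` | intermediate
19 | (2S)-4-tert-butoxy-2-{[(2S)-14-(4-benzyloxyphenyl)tetradecan-2-yl]oxy}-4-oxobutanoic isobutyl carbonic anhydride | `CC(C)COC(=O)OC(=O)[C@H](CC(=O)OC(C)(C)C)O[C@@H](C)CCCCCCCCCCCCc1ccc(OCc2ccccc2)cc1` | intermediate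
20 | tert-butyl (3S)-5-diazo-4-oxo-3-{[(2S)-14-(4-benzyloxyphenyl)tetradecan-2-yl]oxy}pentanoate | `[N-]=[N+]=CC(=O)[C@H](CC(=O)OC(C)(C)C)O[C@@H](C)CCCCCCCCCCCCc1ccc(OCc2ccccc2)cc1` | intermediate
21 | tert-butyl 2-[(2S,5S)-5-{12-[4-(benzyloxy)phenyl]dodecyl}-5-methyl-3-oxooxolan-2-yl]acetate | `C[C@]1(CCCCCCCCCCCCc2ccc(OCc3ccccc3)cc2)CC(=O)[C@H](CC(=O)OC(C)(C)C)O1` | intermediate
22 | tert-butyl 2-[(2S,3S,5S)-5-{12-[4-(benzyloxy)phenyl]dodecyl}-3-hydroxy-3,5-dimethyloxolan-2-yl]acetate | `C[C@]1(CCCCCCCCCCCCc2ccc(OCc3ccccc3)cc2)C[C@](C)(O)[C@H](CC(=O)OC(C)(C)C)O1` | intermediate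
23 | 2-[(2S,3S,5S)-5-{12-[4-(benzyloxy)phenyl]dodecyl}-3-hydroxy-3,5-dimethyloxolan-2-yl]acetic acid | `C[C@]1(CCCCCCCCCCCCc2ccc(OCc3ccccc3)cc2)C[C@](C)(O)[C@H](CC(=O)O)O1` | intermediate
24 | (3aS,5S,6aS)-5-{12-[4-(benzyloxy)phenyl]dodecyl}-5,6a-dimethylhexahydrofuro[3,2-b]furan-2-one | `C[C@]1(CCCCCCCCCCCCc2ccc(OCc3ccccc3)cc2)C[C@]2(C)OC(=O)C[C@@H]2O1` | intermediate
25 | plakortone N, (3aS,5S,6aS)-5-[12-(4-hydroxyphenyl)dodecyl]-5,6a-dimethylhexahydrofuro[3,2-b]furan-2-one | `C[C@]1(CCCCCCCCCCCCc2ccc(O)cc2)C[C@]2(C)OC(=O)C[C@@H]2O1` | target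

## Step count and risks

Total step count: 11. Longest linear sequence: 11 steps (1 to 25).

**Step 8 (key step).** The carbenoid may be consumed before it reaches the C5–H bond: capture by the ester carbonyl oxygen to a six-membered carbonyl ylide, Wolff rearrangement or dimerisation. The insertion may also run stepwise, by hydride transfer to an oxocarbenium ion and a rhodium enolate, which would erode retention at C5.

The fallback sets out from 7 and returns at 24, after which step 11 follows. It sets C5 by a reagent-controlled ketone allylation and closes both rings by a divalent-palladium hydroxycyclisation–carbonylation–lactonisation instead of carbenoid chemistry. Dess–Martin oxidation of 7 should give 14-[4-(benzyloxy)phenyl]tetradecan-2-one F1. Catalytic asymmetric allylboration (allyldiisopropoxyborane, 3,3'-dibromo-BINOL of the handedness that leads to the 4S carbinol) should give (4S)-16-[4-(benzyloxy)phenyl]-4-methylhexadec-1-en-4-ol F2, whose enantiomeric purity is to be checked at this stage. Tsuji–Wacker oxidation (PdCl2 cat., CuCl, O2, DMF/H2O) should give (4S)-16-[4-(benzyloxy)phenyl]-4-hydroxy-4-methylhexadecan-2-one F3. Addition of vinylmagnesium bromide with CeCl3 at −78 °C, cold enough to outrun retro-aldol cleavage, should give (3S,5S)-17-[4-(benzyloxy)phenyl]-3,5-dimethylheptadec-1-ene-3,5-diol F4. Only modest 1,3-induction is expected at the new carbinol carbon, so a chromatographic separation of diastereomers is planned here or after the next operation. PdCl2 (cat.), CuCl2, NaOAc and AcOH under CO (1 atm) should then let the hydroxyl at the future C5 add to the alkene, CO insert into the C–Pd bond and the allylic tertiary hydroxyl close the lactone. For geometric reasons this can only give the cis-fused bicycle 24.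

**Step 9.** Facial selectivity of the methyl transfer may be poor, because the C5 chain lies on the face anti to the C3a arm and opposes the directing effect of the arm. Ketone 21 may also epimerise at C3a before addition, so it should be used without storage.

The fallback sets out from 21 and returns at 24. It fixes the C6a configuration by the ring fusion instead of by a facial preference. Takai–Lombardo methylenation (Zn, CH2Br2, TiCl4, THF/CH2Cl2, non-basic) should give tert-butyl 2-[(2S,5S)-5-{12-[4-(benzyloxy)phenyl]dodecyl}-5-methyl-3-methylideneoxolan-2-yl]acetate F5. TFA/CH2Cl2 should give 2-[(2S,5S)-5-{12-[4-(benzyloxy)phenyl]dodecyl}-5-methyl-3-methylideneoxolan-2-yl]acetic acid F6. Iodolactonisation (I2, NaHCO3, MeCN, 0 °C, 5-exo-trig) lets the carboxylate reach C6a only from the face of its own arm. It should give (3aS,5S,6aS)-5-{12-[4-(benzyloxy)phenyl]dodecyl}-6a-(iodomethyl)-5-methylhexahydrofuro[3,2-b]furan-2-one F7. Radical deiodination (Bu3SnH, AIBN, toluene, 80 °C) turns CH2I into the C6a methyl group and should give 24.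

**Step 5.** Alkylation by the bromo ester next to the bulky secondary alkoxy group may be slow. The thermally fragile sodium glycolate enolate could then decompose with loss of the auxiliary, or react with lower diastereoselectivity.

The fallback sets out from 13 and returns at 16. The enolate 15 is alkylated with allyl iodide, the most reactive class of electrophile for glycolate enolates, and the ester carbon is then unveiled by oxidation. Allylation should give (4R)-4-benzyl-3-[(2S)-2-{[(2S)-14-(4-benzyloxyphenyl)tetradecan-2-yl]oxy}pent-4-enoyl]-1,3-oxazolidin-2-one F8. Lemieux–Johnson cleavage (OsO4 cat., NaIO4, 2,6-lutidine, dioxane/H2O) should give (3S)-4-[(4R)-4-benzyl-2-oxo-1,3-oxazolidin-3-yl]-3-{[(2S)-14-(4-benzyloxyphenyl)tetradecan-2-yl]oxy}-4-oxobutanal F9. Pinnick oxidation (NaClO2, NaH2PO4, 2-methylbut-2-ene, tBuOH/H2O) should give (3S)-4-[(4R)-4-benzyl-2-oxo-1,3-oxazolidin-3-yl]-3-{[(2S)-14-(4-benzyloxyphenyl)tetradecan-2-yl]oxy}-4-oxobutanoic acid F10. tert-Butylation with tert-butyl 2,2,2-trichloroacetimidate (cyclohexane/CH2Cl2, rt) should give 16.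

## Further compounds

F1 | step 8 | 14-[4-(benzyloxy)phenyl]tetradecan-2-one | `CC(=O)CCCCCCCCCCCCc1ccc(OCc2ccccc2)cc1`
F2 | step 8 | (4S)-16-[4-(benzyloxy)phenyl]-4-methylhexadec-1-en-4-ol | `C[C@](O)(CCCCCCCCCCCCc1ccc(OCc2ccccc2)cc1)CC=C`
F3 | step 8 | (4S)-16-[4-(benzyloxy)phenyl]-4-hydroxy-4-methylhexadecan-2-one | `C[C@](O)(CCCCCCCCCCCCc1ccc(OCc2ccccc2)cc1)CC(C)=O`
F4 | step 8 | (3S,5S)-17-[4-(benzyloxy)phenyl]-3,5-dimethylheptadec-1-ene-3,5-diol | `C[C@](O)(CCCCCCCCCCCCc1ccc(OCc2ccccc2)cc1)C[C@](C)(O)C=C`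
F5 | step 9 | tert-butyl 2-[(2S,5S)-5-{12-[4-(benzyloxy)phenyl]dodecyl}-5-methyl-3-methylideneoxolan-2-yl]acetate | `C[C@]1(CCCCCCCCCCCCc2ccc(OCc3ccccc3)cc2)CC(=C)[C@H](CC(=O)OC(C)(C)C)O1`
F6 | step 9 | 2-[(2S,5S)-5-{12-[4-(benzyloxy)phenyl]dodecyl}-5-methyl-3-methylideneoxolan-2-yl]acetic acid | `C[C@]1(CCCCCCCCCCCCc2ccc(OCc3ccccc3)cc2)CC(=C)[C@H](CC(=O)O)O1`
F7 | step 9 | (3aS,5S,6aS)-5-{12-[4-(benzyloxy)phenyl]dodecyl}-6a-(iodomethyl)-5-methylhexahydrofuro[3,2-b]furan-2-one | `C[C@]1(CCCCCCCCCCCCc2ccc(OCc3ccccc3)cc2)C[C@]2(CI)OC(=O)C[C@@H]2O1`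
F8 | step 5 | (4R)-4-benzyl-3-[(2S)-2-{[(2S)-14-(4-benzyloxyphenyl)tetradecan-2-yl]oxy}pent-4-enoyl]-1,3-oxazolidin-2-one | `O=C1OC[C@@H](Cc2ccccc2)N1C(=O)[C@H](CC=C)O[C@@H](C)CCCCCCCCCCCCc1ccc(OCc2ccccc2)cc1`
F9 | step 5 | (3S)-4-[(4R)-4-benzyl-2-oxo-1,3-oxazolidin-3-yl]-3-{[(2S)-14-(4-benzyloxyphenyl)tetradecan-2-yl]oxy}-4-oxobutanal | `O=C1OC[C@@H](Cc2ccccc2)N1C(=O)[C@H](CC=O)O[C@@H](C)CCCCCCCCCCCCc1ccc(OCc2ccccc2)cc1`
F10 | step 5 | (3S)-4-[(4R)-4-benzyl-2-oxo-1,3-oxazolidin-3-yl]-3-{[(2S)-14-(4-benzyloxyphenyl)tetradecan-2-yl]oxy}-4-oxobutanoic acid | `O=C1OC[C@@H](Cc2ccccc2)N1C(=O)[C@H](CC(=O)O)O[C@@H](C)CCCCCCCCCCCCc1ccc(OCc2ccccc2)cc1`
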